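**Plan**
Retrosynthesis: the last cut removes C13=C16 and C14=C15. The side chain ends in an acyclic 2-substituted buta-1,3-diene, C13(=C16)–C14=C15, on the C11–C12 tether off ring B of the trans-decalin, and this unit equals a terminal C13≡C14 alkyne plus ethylene.
Further cuts: the C19–O ester (p-coumaric acid, phenol masked as acetate), C13≡C14 (one-carbon alkyne homologation), C12=C13 (Wittig), back to a 19-hydroxylated 12,8α-lactone of the sclareolide type.
The lactone comes from (+)-podocarpic acid by opening aromatic ring C: Birch reduction, ozonolysis of the C12=C13 enol ether, decarbonylation (old C13 lost, old C14 becomes C17), α-epoxidation of C8=C9, eliminative epoxide opening with lactonisation, hydrogenation.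
Forward: no ring is built. Rings A/B come intact from podocarpic acid, ring C is cut open so that C11–C12 become the side chain, which grows by two one-carbon steps and finally by ethylene.
Stereochemistry: C4, C5 and C10 from podocarpic acid; C8 (8α-O) from α-face epoxidation anti to the axial C10 methyl; C9 (9α-H) from α-face hydrogenation of the butenolide; the E cinnamate from p-coumaric acid.

Key step: step 16

Remark: diterpenoid numbering is used throughout (podocarpane C14 becomes labdane C17 in step 5); natural (+)-podocarpic acid is assumed to be the commercial enantiomer; the alkyne is built by homologating the lactol because a C12 leaving group beside the free 8α-OH would close to the 8α,12-ether.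

**Route**

Step 1
Reactants: 1 (+)-podocarpic acid
Product: 2 methyl 12-methoxypodocarpa-8,11,13-trien-19-oate
Conditions: MeI (excess), K2CO3, DMF, rt to 50 °C
Reagents that add atoms: iodomethane, CI
Why: Double O-methylation (Williamson ether synthesis and carboxylate alkylation, SN2 on MeI) works although the C4 carboxyl is axial and neopentyl, because the carboxylate attacks through oxygen, and no stereocentre is touched.

Step 2
Reactants: 2 methyl 12-methoxypodocarpa-8,11,13-trien-19-oate
Product: 3 12-methoxypodocarpa-8,11,13-trien-19-ol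
Conditions: LiAlH4, THF, reflux; aqueous work-up
Reagents that add atoms: none
Why: Hydride reduction of the hindered axial ester with LiAlH4 at reflux gives the primary C19 alcohol, the anisole ring being inert and C4 keeping its configuration.

Step 3
Reactants: 3 12-methoxypodocarpa-8,11,13-trien-19-ol
Product: 4 12-methoxypodocarpa-8,12-dien-19-ol
Conditions: Li, NH3(l)/THF, t-BuOH, −78 to −33 °C; then solid NH4Cl
Reagents that add atoms: none
Why: Birch reduction of the anisole ring gives the unconjugated 1,4-diene in which the methoxy-bearing carbon and both alkyl-bearing carbons stay olefinic (C12=C13 enol ether, tetrasubstituted C8=C9), the C19 alkoxide is inert, and no stereocentre forms.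

Step 4
Reactants: 4 12-methoxypodocarpa-8,12-dien-19-ol
Product: 6 methyl 19-hydroxy-13-oxo-12,13-secopodocarp-8-en-12-oate, via methyl 13-hydroperoxy-19-hydroxy-13-methoxy-12,13-secopodocarp-8-en-12-oate 5 (not isolated)
Conditions: O3 (1.0 equiv, dye end point), CH2Cl2/MeOH 4:1, pyridine (cat.), −78 °C; then Me2S, −78 °C to rt
Reagents that add atoms: ozone, [O-][O+]=O
Why: Ozonolysis of a Birch diene in methanol should cleave the enol ether double bond, the methoxy-bearing C12 becoming the methyl ester and the C13 carbonyl oxide being trapped by methanol as hydroperoxide 5, which Me2S reduces to the aldehyde, while one equivalent of ozone with pyridine should spare the tetrasubstituted C8=C9 bond.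

Step 5
Reactants: 6 methyl 19-hydroxy-13-oxo-12,13-secopodocarp-8-en-12-oate
Product: 7 methyl 19-hydroxy-13,14,15,16-tetranorlabd-8-en-12-oate
Conditions: RhCl(PPh3)3 (1.1 equiv), toluene, reflux, degassed
Reagents that add atoms: none
Why: Tsuji–Wilkinson decarbonylation (aldehyde C–H oxidative addition to Rh(I), CO extrusion, C–H reductive elimination) turns the C14H2–CHO arm into the C17 methyl group under neutral conditions that leave the ester, the alcohol and the alkene alone, reductive elimination at the primary carbon being expected to outrun allyl isomerisation.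

Step 6
Reactants: 7 methyl 19-hydroxy-13,14,15,16-tetranorlabd-8-en-12-oate
Product: 8 methyl 8α,9α-epoxy-19-hydroxy-13,14,15,16-tetranorlabdan-12-oate
Conditions: mCPBA (1.1 equiv), CH2Cl2, 0 °C; wash with aq. NaHCO3/Na2S2O3
Reagents that add atoms: 3-chloroperoxybenzoic acid, OOC(=O)c1cccc(Cl)c1
Why: Prilezhaev epoxidation of the electron-rich tetrasubstituted alkene should occur from the α face because the axial C10 methyl group shields the β face, which sets the C8–O bond α (the C9–O bond, also α, is removed in the next step).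

Step 7
Reactants: 8 methyl 8α,9α-epoxy-19-hydroxy-13,14,15,16-tetranorlabdan-12-oate
Product: 10 19-hydroxy-13,14,15,16-tetranorlabd-9(11)-en-12,8α-olide, via methyl (9(11)Z)-8α,19-dihydroxy-13,14,15,16-tetranorlabd-9(11)-en-12-oate 9 (not isolated)
Conditions: DBU (0.3 equiv), toluene, 80 °C
Reagents that add atoms: none
Why: E1cB opening of the β,γ-epoxy ester (the C11 enolate expels the C9–O bond) gives γ-hydroxy enoate 9 with the C8–O bond and its α configuration untouched, and the tertiary hydroxyl then closes onto the cis ester to form the butenolide.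

Step 8
Reactants: 10 19-hydroxy-13,14,15,16-tetranorlabd-9(11)-en-12,8α-olide
Product: 11 19-hydroxy-13,14,15,16-tetranorlabdan-12,8α-olide (19-hydroxysclareolide, 9α-H)
Conditions: H2 (4 atm), 5% Rh/Al2O3, EtOAc, rt
Reagents that add atoms: none
Why: Heterogeneous hydrogenation should deliver hydrogen to the trisubstituted butenolide C9=C11 bond from the α face, the β face being blocked by the C8 and C10 methyl groups, which sets 9α-H (trans-fused lactone as in sclareolide), and rhodium is chosen to avoid hydrogenolysis of the allylic C8–O bond.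

Step 9
Reactants: 11 19-hydroxy-13,14,15,16-tetranorlabdan-12,8α-olide
Product: 12 8α,12-epoxy-13,14,15,16-tetranorlabdane-12,19-diol (lactol, anomers)
Conditions: DIBAL-H (2.5 equiv), CH2Cl2, −78 °C; Rochelle salt
Reagents that add atoms: none
Why: DIBAL-H half-reduction of the γ-lactone stops at the aluminium hemiacetal at −78 °C and gives the lactol on work-up, one extra equivalent covering the C19 alkoxide.

Step 10
Reactants: 12 8α,12-epoxy-13,14,15,16-tetranorlabdane-12,19-diol
Product: 13 13-methoxy-14,15,16-trinorlabd-12-ene-8α,19-diol (E/Z mixture)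
Conditions: MeOCH2PPh3Cl (4 equiv), KOt-Bu (3.8 equiv), THF, 0 °C to rt
Reagents that add atoms: (methoxymethyl)triphenylphosphonium chloride, COC[P+](c1ccccc1)(c1ccccc1)c1ccccc1.[Cl-]
Why: Wittig methoxymethylenation of the lactol through its ring-opened hydroxy aldehyde adds C13 as an enol ether, the excess ylide merely deprotonating the two hydroxyl groups and the alkene geometry being irrelevant.

Step 11
Reactants: 13 13-methoxy-14,15,16-trinorlabd-12-ene-8α,19-diol
Product: 15 8α,13-epoxy-14,15,16-trinorlabdane-13,19-diol (six-membered lactol, anomers), via 8α,13-epoxy-13-methoxy-14,15,16-trinorlabdan-19-ol 14 (not isolated)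
Conditions: 1 M aq. HCl, THF, rt
Reagents that add atoms: water, O
Why: Acid hydrolysis of the enol ether proceeds by protonation at C12, trapping of the C13 oxocarbenium ion by the 8α-OH as cyclic methyl acetal 14 and exchange of methoxy for hydroxyl, which gives a masked C13 aldehyde under conditions mild enough to spare the tertiary carbinol.

Step 12
Reactants: 15 8α,13-epoxy-14,15,16-trinorlabdane-13,19-diol
Product: 16 15,16-dinorlabd-13-yne-8α,19-diol
Conditions: dimethyl (1-diazo-2-oxopropyl)phosphonate (2 equiv), K2CO3, MeOH, rt to 40 °C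
Reagents that add atoms: dimethyl (1-diazo-2-oxopropyl)phosphonate, COP(=O)(OC)C(=[N+]=[N-])C(C)=O
Why: Seyferth–Gilbert homologation with the Bestmann–Ohira reagent (methanolysis to the diazomethylphosphonate anion, addition to the aldehyde in equilibrium with the lactol, phosphate elimination, loss of N2 and 1,2-hydrogen shift) gives the terminal C13≡C14 alkyne with C14 as the new carbon, the carbonate base leaving both alcohols free.

Step 13
Reactants: 17 p-coumaric acid
Product: 18 (E)-4-acetoxycinnamic acid
Conditions: Ac2O, pyridine, rt; aqueous work-up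
Reagents that add atoms: acetic anhydride, CC(=O)OC(C)=O
Why: O-Acetylation of the phenol masks it for the coupling, any mixed anhydride at the carboxyl group being hydrolysed on aqueous work-up and the E alkene being untouched.

Step 14
Reactants: 16 15,16-dinorlabd-13-yne-8α,19-diol; 18 (E)-4-acetoxycinnamic acid
Product: 19 8α-hydroxy-15,16-dinorlabd-13-yn-19-yl (E)-4-acetoxycinnamate
Conditions: EDC·HCl (1.5 equiv), DMAP (0.5 equiv), CH2Cl2, 0 °C to rt
Reagents that add atoms: (E)-4-acetoxycinnamic acid (18), CC(=O)Oc1ccc(/C=C/C(=O)O)cc1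
Why: Steglich esterification (carbodiimide activation, DMAP acyl transfer) acylates the primary C19 alcohol while the tertiary 8α-OH is too hindered to compete, and the E cinnamate geometry and the alkyne are retained.

Step 15
Reactants: 19 8α-hydroxy-15,16-dinorlabd-13-yn-19-yl (E)-4-acetoxycinnamate
Product: 20 8α-hydroxy-15,16-dinorlabd-13-yn-19-yl (E)-p-coumarate
Conditions: K2CO3 (0.2 equiv), MeOH/THF, 0 °C; NH4Cl quench
Reagents that add atoms: none
Why: Base-catalysed methanolysis (transesterification) removes the aryl acetate, whose phenoxide leaving group makes it far more labile than the hindered neopentyl cinnamate.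

Step 16
Reactants: 20 8α-hydroxy-15,16-dinorlabd-13-yn-19-yl (E)-p-coumarate; 21 ethylene
Product: 22 8α-hydroxylabda-13(16),14-dien-19-yl p-hydroxycinnamate (target)
Conditions: Grubbs II (5–10 mol %), ethylene (1 atm), CH2Cl2 (0.02 M), rt; ethyl vinyl ether quench, Ru scavenger, cold chromatography
Reagents that add atoms: ethylene (21), C=C
Why: The ruthenium methylidene formed from the catalyst and ethylene adds to the terminal C13≡C14 alkyne to give a ruthenacyclobutene that opens to a vinyl carbene carrying the new C13=C16 bond, and ethylene then cleaves this carbene by [2+2]/retro-[2+2], forming C14=C15, releasing the 2-substituted buta-1,3-diene and regenerating the methylidene. The closest known reaction type is the ruthenium-catalysed cross enyne metathesis of terminal alkynes with ethylene. No ring closes and no stereocentre forms, so C4, C5, C8, C9 and C10 are not at stake. The step needs chemoselectivity for the alkyne over the cinnamate alkene and the product diene: the cinnamate is 1,2-disubstituted, conjugated and electron-poor and should be a poor partner for the methylidene at room temperature, and excess ethylene keeps the catalyst as the methylidene and suppresses diene homocoupling. The neutral conditions should leave the tertiary 8α-alcohol, the ester and the free phenol untouched, and the sensitive diene passes through no further step.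

**Compound list**
1 | (+)-podocarpic acid | Oc1ccc2c(c1)[C@@]1(C)CCC[C@](C)(C(=O)O)[C@@H]1CC2 | starting material
2 | methyl 12-methoxypodocarpa-8,11,13-trien-19-oate | COc1ccc2c(c1)[C@@]1(C)CCC[C@](C)(C(=O)OC)[C@@H]1CC2 | intermediate
3 | 12-methoxypodocarpa-8,11,13-trien-19-ol | COc1ccc2c(c1)[C@@]1(C)CCC[C@](C)(CO)[C@@H]1CC2 | intermediate
4 | 12-methoxypodocarpa-8,12-dien-19-ol | COC1=CCC2=C(C1)[C@@]1(C)CCC[C@](C)(CO)[C@@H]1CC2 | intermediate
5 | methyl 13-hydroperoxy-19-hydroxy-13-methoxy-12,13-secopodocarp-8-en-12-oate (C13 epimers) | OOC(OC)CC2=C(CC(=O)OC)[C@@]1(C)CCC[C@](C)(CO)[C@@H]1CC2 | intermediate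
6 | methyl 19-hydroxy-13-oxo-12,13-secopodocarp-8-en-12-oate | O=CCC2=C(CC(=O)OC)[C@@]1(C)CCC[C@](C)(CO)[C@@H]1CC2 | intermediate
7 | methyl 19-hydroxy-13,14,15,16-tetranorlabd-8-en-12-oate | CC2=C(CC(=O)OC)[C@@]1(C)CCC[C@](C)(CO)[C@@H]1CC2 | intermediate
8 | methyl 8α,9α-epoxy-19-hydroxy-13,14,15,16-tetranorlabdan-12-oate | C[C@@]23O[C@@]3(CC(=O)OC)[C@@]1(C)CCC[C@](C)(CO)[C@@H]1CC2 | intermediate
9 | methyl (9(11)Z)-8α,19-dihydroxy-13,14,15,16-tetranorlabd-9(11)-en-12-oate | C[C@]2(O)/C(=C\C(=O)OC)[C@@]1(C)CCC[C@](C)(CO)[C@@H]1CC2 | intermediate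
10 | 19-hydroxy-13,14,15,16-tetranorlabd-9(11)-en-12,8α-olide | C[C@@]23OC(=O)C=C3[C@@]1(C)CCC[C@](C)(CO)[C@@H]1CC2 | intermediate
11 | 19-hydroxy-13,14,15,16-tetranorlabdan-12,8α-olide | C[C@@]23OC(=O)C[C@@H]3[C@@]1(C)CCC[C@](C)(CO)[C@@H]1CC2 | intermediate
12 | 8α,12-epoxy-13,14,15,16-tetranorlabdane-12,19-diol (anomers) | C[C@@]23OC(O)C[C@@H]3[C@@]1(C)CCC[C@](C)(CO)[C@@H]1CC2 | intermediate
13 | 13-methoxy-14,15,16-trinorlabd-12-ene-8α,19-diol (E/Z) | COC=CC[C@@H]1[C@@]2(C)CCC[C@](C)(CO)[C@@H]2CC[C@@]1(C)O | intermediate
14 | 8α,13-epoxy-13-methoxy-14,15,16-trinorlabdan-19-ol (anomers) | COC1CC[C@@H]2[C@@]3(C)CCC[C@](C)(CO)[C@@H]3CC[C@@]2(C)O1 | intermediate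
15 | 8α,13-epoxy-14,15,16-trinorlabdane-13,19-diol (anomers) | OC1CC[C@@H]2[C@@]3(C)CCC[C@](C)(CO)[C@@H]3CC[C@@]2(C)O1 | intermediate
16 | 15,16-dinorlabd-13-yne-8α,19-diol | C#CCC[C@@H]1[C@@]2(C)CCC[C@](C)(CO)[C@@H]2CC[C@@]1(C)O | intermediate
17 | p-coumaric acid | O=C(O)/C=C/c1ccc(O)cc1 | starting material
18 | (E)-4-acetoxycinnamic acid | CC(=O)Oc1ccc(/C=C/C(=O)O)cc1 | intermediate
19 | 8α-hydroxy-15,16-dinorlabd-13-yn-19-yl (E)-4-acetoxycinnamate | C#CCC[C@@H]1[C@@]2(C)CCC[C@](C)(COC(=O)/C=C/c3ccc(OC(C)=O)cc3)[C@@H]2CC[C@@]1(C)O | intermediate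
20 | 8α-hydroxy-15,16-dinorlabd-13-yn-19-yl (E)-p-coumarate | C#CCC[C@@H]1[C@@]2(C)CCC[C@](C)(COC(=O)/C=C/c3ccc(O)cc3)[C@@H]2CC[C@@]1(C)O | intermediate
21 | ethylene | C=C | starting material
22 | 8α-hydroxylabda-13(16),14-dien-19-yl p-hydroxycinnamate | C=CC(=C)CC[C@@H]1[C@@]2(C)CCC[C@](C)(COC(=O)/C=C/c3ccc(O)cc3)[C@@H]2CC[C@@]1(C)O | target

**Step count**
Total: 16 steps. Longest linear sequence: 15 steps (steps 1–12 and 14–16 from podocarpic acid); step 13 is a one-step branch.

**Steps most likely to fail**

Step 4. Ozone may not discriminate well enough between the enol ether and the equally electron-rich tetrasubstituted C8=C9 bond, so ring B could be cleaved too. The fallback sets out from 4 and comes back at 6. Catalytic OsO4 with NMO in aqueous acetone should dihydroxylate only the less hindered trisubstituted enol ether, and the resulting hemiketal loses methanol to give the α-ketol 13,19-dihydroxypodocarp-8-en-12-one F1. Lead tetraacetate in methanol/benzene at 0 °C then cleaves the C12–C13 bond of the ketol to the methyl ester and the aldehyde, which is 6.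

Step 5. After CO extrusion the alkyl rhodium hydride is allylic and may equilibrate through an η3-allyl form, so that hydrogen is delivered to C9 and the double bond moves out to C8=C14. The fallback sets out from 6 and comes back at 11; it postpones the loss of C13 until the alkene is gone.
- The aldehyde is masked as the dimethyl acetal methyl 19-hydroxy-13,13-dimethoxy-12,13-secopodocarp-8-en-12-oate F2 (HC(OMe)3, PPTS, MeOH).
- mCPBA gives the α-epoxide methyl 8α,9α-epoxy-19-hydroxy-13,13-dimethoxy-12,13-secopodocarpan-12-oate F3.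
- DBU opens it through methyl (9(11)Z)-8α,19-dihydroxy-13,13-dimethoxy-12,13-secopodocarp-9(11)-en-12-oate F4 to the butenolide 19-hydroxy-13,13-dimethoxy-12,13-secopodocarp-9(11)-en-12,8α-olide F5.
- Hydrogenation over Rh/Al2O3 gives 19-hydroxy-13,13-dimethoxy-12,13-secopodocarpan-12,8α-olide F6.
- PPTS in aqueous acetone frees the aldehyde 19-hydroxy-13-oxo-12,13-secopodocarpan-12,8α-olide F7.
- RhCl(PPh3)3 in toluene at reflux decarbonylates this saturated primary aldehyde, which has no allylic option, to lactone 11.

Step 8. Hydrogen uptake at the hindered C9=C11 bond may be slow, facial selectivity may be poor, or the allylic C8–O bond may be hydrogenolysed. The fallback sets out from 10 and comes back at 11. Excess DIBAL-H reduces the butenolide to (9(11)Z)-13,14,15,16-tetranorlabd-9(11)-ene-8α,12,19-triol F8. Hydroxyl-directed hydrogenation with Crabtree's catalyst (H2, CH2Cl2), in which the allylic 8α-OH binds iridium and delivers hydrogen to the α face of C9, gives 13,14,15,16-tetranorlabdane-8α,12,19-triol F9. TEMPO with PhI(OAc)2 then oxidises the unhindered C12 alcohol, in preference to the neopentyl C19 alcohol, through lactol 12 to lactone 11.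

**Further compounds**
F1 | step 4 | 13,19-dihydroxypodocarp-8-en-12-one (C13 epimers) | O=C1C(O)CC2=C(C1)[C@@]1(C)CCC[C@](C)(CO)[C@@H]1CC2
F2 | step 5 | methyl 19-hydroxy-13,13-dimethoxy-12,13-secopodocarp-8-en-12-oate | COC(OC)CC2=C(CC(=O)OC)[C@@]1(C)CCC[C@](C)(CO)[C@@H]1CC2
F3 | step 5 | methyl 8α,9α-epoxy-19-hydroxy-13,13-dimethoxy-12,13-secopodocarpan-12-oate | COC(OC)C[C@@]23O[C@@]3(CC(=O)OC)[C@@]1(C)CCC[C@](C)(CO)[C@@H]1CC2
F4 | step 5 | methyl (9(11)Z)-8α,19-dihydroxy-13,13-dimethoxy-12,13-secopodocarp-9(11)-en-12-oate | COC(OC)C[C@]2(O)/C(=C\C(=O)OC)[C@@]1(C)CCC[C@](C)(CO)[C@@H]1CC2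
F5 | step 5 | 19-hydroxy-13,13-dimethoxy-12,13-secopodocarp-9(11)-en-12,8α-olide | COC(OC)C[C@@]23OC(=O)C=C3[C@@]1(C)CCC[C@](C)(CO)[C@@H]1CC2
F6 | step 5 | 19-hydroxy-13,13-dimethoxy-12,13-secopodocarpan-12,8α-olide | COC(OC)C[C@@]23OC(=O)C[C@@H]3[C@@]1(C)CCC[C@](C)(CO)[C@@H]1CC2
F7 | step 5 | 19-hydroxy-13-oxo-12,13-secopodocarpan-12,8α-olide | O=CC[C@@]23OC(=O)C[C@@H]3[C@@]1(C)CCC[C@](C)(CO)[C@@H]1CC2
F8 | step 8 | (9(11)Z)-13,14,15,16-tetranorlabd-9(11)-ene-8α,12,19-triol | C[C@]2(O)/C(=C\CO)[C@@]1(C)CCC[C@](C)(CO)[C@@H]1CC2
F9 | step 8 | 13,14,15,16-tetranorlabdane-8α,12,19-triol | OCC[C@@H]1[C@@]2(C)CCC[C@](C)(CO)[C@@H]2CC[C@@]1(C)O
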